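A small charge of D, 0.019 M, goes under the same gas as the two earlier runs, and what I watch on repeating it is the D column.

| flask | D | G | remark | time |
|---|---|---|---|---|
| epsilon | 0.027 M | 0.77 mM (held) | run made earlier |  |
| alpha | 0.042 M | 0.77 mM (held) | run made earlier |  |
| flask | 0.019 M | 0.77 mM (held) |  | 30 min |

- epsilon (time / min: Z / %, D / %): 5.00: 3.3, 96.5; 10.0: 5.8, 92.2; 15.0: 8.6, 88.8; 20.0: 9.8, 84.1; 25.0: 12.4, 79.8; 30.0: 12.5, 76.9
- alpha (time / min: Z / %, D / %): 2.50: 1.2, 99.1; 4.00: 2.5, 98.3; 6.00: 3.4, 96.5; 10.0: 5.0, 93.2; 20.0: 7.0, 86.7; 30.0: 11.5, 79.4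

(scatter of a reading: 0.5 percentage points)

- how much Z there is at 30 min, in percent of the D charged
- the change that raises the amount of Z at 30 min, in percent of the D charged most ("none" if none brings more than 2 percentage points) (amber / red / none)
- amount of Z at 30 min, in percent of the D charged, after amber

- amber: doubling the saturation concentration of G, all else as stated
- red: doubling the transfer coefficient of G, all else as stated

- the numbers in the tables scatter by 0.5 percentage points (one standard deviation)
- at the start none of G is in solution

With the gas held, I freeze the dissolved level of G. D then falls as a pseudo-first-order reactant, with k′ = ln(charge / D left) / time. The last readings give 0.00876 min⁻¹ in epsilon and 0.00769 min⁻¹ in alpha. I assume the reciprocal of k′ is a straight line in c_D, with the slope standing for gas transfer. At this charge that gives 0.00945 min⁻¹. This k′, the loss constant of D with dissolved G frozen, is what I carry.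

First the main step alone: D left is 75.3%, so Z would be 24.7%. Now add a loss of Z. At the last readings D plus Z falls short of the charge by 10.6% in epsilon and 9.10% in alpha. Taking off their mean, my Z is 14.8%, which is 60.1% of the D turned over.

Then the gas. Amber, I reckon, doubles k′. Red, I reckon, halves the slope part of the reciprocal, giving 0.0104 min⁻¹. Holding that share, amber gives 26.0% and red 16.2%, so in my reckoning amber gains more than red.

The forecast says 12.5%, amber and 18%: “Amber nearly doubles k (to about 0.016 /min), giving Z ≈ 18%”. My figures for Z, plain and under amber, both stand higher than its figures.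

The flask gives 15.0%. Amber brings 11 percentage points against 2.9 points for red, and reaches 26.3%, where the forecast had 18%.

    G ⇌ Q, rate k1*(csat - [Q]) (kL = 0.0144 s⁻¹)
    D + Q → Z (k = 0.344 M⁻¹ s⁻¹)
    Q + Z → J (k = 0.00931 M⁻¹ s⁻¹)
    Z ⇌ E (K = 1.17, k = 0.00116 s⁻¹)
    Q ⇌ L (K = 7.90, k = 0.00461 s⁻¹)

In the flask, D and Q made Z while Q stood at 4.36 × 10⁻⁴ M at 3.00 min and 5.22 × 10⁻⁴ M at 30.0 min, and D was 75% at the end against my frozen 75.3%. Alongside, Z passed to E, a net 10.2% against 25.2% made up to 30 min. The same flask left until 50 min has frozen k′ leaving 62.3% of D, and it holds 59.7%, with Q at 5.68 × 10⁻⁴ M.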